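**Strategy.** Everything rests on the C6′–C7′ bond of the side chain (numbered from the exocyclic =CH, C1′), the central CH2–CH2 bond of the 1,5-diene between the C4′=C5′ and C8′=C9′ E-trisubstituted alkenes; both carbons are primary allylic. The key step makes this bond in one operation by α,α′-selective cross-coupling of an allylbarium reagent with an allylic bromide, with both alkene geometries already in place and no activating group to remove. Its precursors are a geranyl-chloride-derived chloride whose aldehyde is masked as a dioxolane and an (E)-allylic bromide carrying a 3-furyl group as the latent butenolide ring; the (S)-α-alkylidene-γ-lactone ring is attached last by Horner–Wadsworth–Emmons olefination.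

Key step: step 6

Remark: the hemiacetal carbon of the hydroxybutenolide and C3 of the phosphono lactone are carried as epimer mixtures; both centres vanish in the following step.

**Step 1**
Reactants: 1 geranyl chloride [(2E)-1-chloro-3,7-dimethylocta-2,6-diene]
Product: 2 (4E)-6-chloro-4-methylhex-4-enal
Conditions: O3 (1.0 equiv, metered), pyridine, CH2Cl2, −78 °C
Reagents that add atoms: ozone [O-][O+]=O
Why: Chemoselective ozonolysis: ozone should cleave the electron-rich terminal alkene much faster than the 2,3-alkene, which is deactivated by the allylic chloride (as with geranyl esters), and pyridine turns the carbonyl oxide into the aldehyde without a nucleophilic reductant; the E-alkene is untouched.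

**Step 2**
Reactants: 2 (4E)-6-chloro-4-methylhex-4-enal
Product: 3 2-[(3E)-5-chloro-3-methylpent-3-en-1-yl]-1,3-dioxolane
Conditions: TMSOCH2CH2OTMS, TMSOTf (cat.), CH2Cl2, −78 °C
Reagents that add atoms: 1,2-bis(trimethylsilyloxy)ethane C[Si](C)(C)OCCO[Si](C)(C)C
Why: Noyori acetalisation is aprotic and cold, so the aldehyde should be protected without solvolysis of the allylic chloride.

**Step 3**
Reactants: 4 5-bromo-2-methylpent-2-ene; 5 3-bromofuran
Product: 7 3-(4-methylpent-3-en-1-yl)furan (perillene), via homoprenyl Grignard 6 (not isolated)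
Conditions: Mg, THF, rt; then 5, NiCl2(dppp) (cat.), Et2O, reflux
Reagents that add atoms: none
Why: Kumada–Corriu coupling: Ni(0) inserts into the furan C3–Br bond, the primary alkyl Grignard transmetalates and reductive elimination follows, with dppp suppressing β-hydride elimination.

**Step 4**
Reactants: 7 3-(4-methylpent-3-en-1-yl)furan
Product: 8 (2E)-5-(furan-3-yl)-2-methylpent-2-en-1-ol
Conditions: SeO2 (cat.), t-BuOOH, salicylic acid (cat.), CH2Cl2, rt
Reagents that add atoms: selenium dioxide O=[Se]=O (catalytic oxygen carrier); tert-butyl hydroperoxide CC(C)(C)OO (terminal oxygen source)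
Why: Sharpless catalytic SeO2 allylic oxidation (ene reaction, then [2,3]-sigmatropic shift) should hydroxylate the methyl group trans to the chain of the gem-dimethyl alkene, giving the E-allylic alcohol as in the ω-oxidation of prenyl termini of furanoterpenes.

**Step 5**
Reactants: 8 (2E)-5-(furan-3-yl)-2-methylpent-2-en-1-ol
Product: 9 3-[(3E)-5-bromo-4-methylpent-3-en-1-yl]furan
Conditions: CBr4, PPh3, CH2Cl2, 0 °C
Reagents that add atoms: carbon tetrabromide BrC(Br)(Br)Br
Why: Appel reaction: neutral SN2 displacement of the oxyphosphonium at the primary allylic carbon should give the bromide without allylic transposition or acid that would harm the furan.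

**Step 6 (key step)**
Reactants: 3 2-[(3E)-5-chloro-3-methylpent-3-en-1-yl]-1,3-dioxolane; 9 3-[(3E)-5-bromo-4-methylpent-3-en-1-yl]furan
Product: 11 2-[(3E,7E)-10-(furan-3-yl)-3,7-dimethyldeca-3,7-dien-1-yl]-1,3-dioxolane, via allylbarium chloride 10 (not isolated)
Conditions: BaI2, lithium biphenylide, THF, rt (reactive Ba); 3, −78 °C; then 9 (0.8 equiv), THF, −78 °C
Reagents that add atoms: none
Why: Reactive barium inserts into the allylic C–Cl bond of 3 at −78 °C to give σ-allylbarium 10, which at this temperature should neither undergo 1,3-metal shift nor lose its E geometry, and which attacks the primary carbon of bromide 9 through its own α-carbon (SN2-type α,α′ union), so the CH2–CH2 bond of the 1,5-diene forms with both trisubstituted alkenes already in place. The closest known reaction type is the Yamamoto allylbarium α,α′-selective allyl–allyl cross-coupling used for all-E polyprenoid 1,5-dienes. No ring is closed and no stereocentre is formed; the two E geometries come from geranyl chloride and from the SeO2 oxidation. The step needs α- over γ-attack at both partners, retention of alkene geometry and cross- over homo-coupling. These are secured by the γ,γ-disubstituted terminus of 10 (γ-attack would build a quaternary centre), the unhindered primary bromide of 9, complete formation of 10 before 9 is added, and −78 °C throughout. The dioxolane and the 3-alkylfuran are inert to the organobarium, which is why the aldehyde and the butenolide are carried in these masked forms.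

**Step 7**
Reactants: 11 2-[(3E,7E)-10-(furan-3-yl)-3,7-dimethyldeca-3,7-dien-1-yl]-1,3-dioxolane
Product: 13 4-[(3E,7E)-10-(1,3-dioxolan-2-yl)-4,8-dimethyldeca-3,7-dien-1-yl]-5-hydroxyfuran-2(5H)-one, via furan endoperoxide 12 (not isolated)
Conditions: O2, hν, rose bengal (cat.), i-Pr2NEt, CH2Cl2, −78 °C
Reagents that add atoms: oxygen O=O
Why: Kernan–Faulkner photooxygenation: singlet oxygen should add [4+2] to the furan far faster than it undergoes ene reaction with the trisubstituted alkenes at −78 °C, and the hindered base removes the less hindered bridgehead hydrogen (remote from the alkyl group), so the carbonyl ends up distal to the side chain.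

**Step 8**
Reactants: 13 4-[(3E,7E)-10-(1,3-dioxolan-2-yl)-4,8-dimethyldeca-3,7-dien-1-yl]-5-hydroxyfuran-2(5H)-one
Product: 16 (4E,8E)-4,8-dimethyl-11-(5-oxo-2,5-dihydrofuran-3-yl)undeca-4,8-dienal, via sodium hydroxy enoate 14 (not isolated), via butenolide dioxolane 15 (not isolated)
Conditions: NaBH4, EtOH, 0 °C; then 2 M HCl, THF, rt
Reagents that add atoms: water O
Why: In the basic borohydride medium the hydroxybutenolide opens to the formyl carboxylate, whose aldehyde is reduced (NaBH4 reduction); acidification should close the Z-hydroxy acid to the 4-substituted butenolide and hydrolyse the dioxolane (acetal hydrolysis).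

**Step 9**
Reactants: 17 (S)-5-(hydroxymethyl)dihydrofuran-2(3H)-one
Product: 18 (S)-5-oxotetrahydrofuran-2-carbaldehyde
Conditions: Dess–Martin periodinane, NaHCO3, CH2Cl2, 0 °C to rt; used crude
Reagents that add atoms: none
Why: Dess–Martin oxidation under buffered, non-basic conditions should give the α-acyloxy aldehyde without epimerisation.

**Step 10**
Reactants: 18 (S)-5-oxotetrahydrofuran-2-carbaldehyde
Product: 19 (S)-5-(2-methylprop-1-en-1-yl)dihydrofuran-2(3H)-one
Conditions: i-PrPPh3I, n-BuLi, THF, 0 °C; then 18, −78 °C to rt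
Reagents that add atoms: isopropyltriphenylphosphonium iodide CC(C)[P+](c1ccccc1)(c1ccccc1)c1ccccc1.[I-]
Why: Wittig olefination with the non-stabilised isopropylidene ylide at −78 °C should outrun enolisation of the aldehyde and attack on the lactone, so the (S) centre from the L-glutamic-acid-derived lactone is carried over unchanged.

**Step 11**
Reactants: 19 (S)-5-(2-methylprop-1-en-1-yl)dihydrofuran-2(3H)-one
Product: 21 diethyl [(5S)-5-(2-methylprop-1-en-1-yl)-2-oxotetrahydrofuran-3-yl]phosphonate (C3 epimers), via vinyl phosphate 20 (not isolated)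
Conditions: LDA (1.1 equiv), THF, −78 °C; ClP(O)(OEt)2; then LDA (2 equiv), −78 °C to rt; AcOH
Reagents that add atoms: diethyl chlorophosphate CCOP(=O)(Cl)OCC
Why: Wiemer vinyl phosphate–phosphonate rearrangement: O-phosphorylation of the lactone enolate and LDA-induced 1,3-migration of phosphorus from O to C should give the α-phosphono lactone, with C5 untouched.

**Step 12**
Reactants: 16 (4E,8E)-4,8-dimethyl-11-(5-oxo-2,5-dihydrofuran-3-yl)undeca-4,8-dienal; 21 diethyl [(5S)-5-(2-methylprop-1-en-1-yl)-2-oxotetrahydrofuran-3-yl]phosphonate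
Product: 22 (3E,5S)-3-[(4E,8E)-4,8-dimethyl-11-(5-oxo-2,5-dihydrofuran-3-yl)undeca-4,8-dien-1-ylidene]-5-(2-methylprop-1-en-1-yl)dihydrofuran-2(3H)-one
Conditions: LiCl, DBU, MeCN, 0 °C to rt
Reagents that add atoms: none
Why: Horner–Wadsworth–Emmons olefination under Masamune–Roush conditions: reversible addition and syn-elimination should favour the thermodynamically preferred E-alkylidene lactone (chain anti to the carbonyl), and the mild amine base leaves the butenolide and the C5 stereocentre alone.

**Compound list**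
1 | geranyl chloride, (2E)-1-chloro-3,7-dimethylocta-2,6-diene | CC(C)=CCC/C(C)=C/CCl | starting material
2 | (4E)-6-chloro-4-methylhex-4-enal | O=CCC/C(C)=C/CCl | intermediate
3 | 2-[(3E)-5-chloro-3-methylpent-3-en-1-yl]-1,3-dioxolane | C1(CC/C(C)=C/CCl)OCCO1 | intermediate
4 | 5-bromo-2-methylpent-2-ene | CC(C)=CCCBr | starting material
5 | 3-bromofuran | Brc1ccoc1 | starting material
6 | (4-methylpent-3-en-1-yl)magnesium bromide | CC(C)=CCC[Mg]Br | intermediate
7 | 3-(4-methylpent-3-en-1-yl)furan (perillene) | CC(C)=CCCc1ccoc1 | intermediate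
8 | (2E)-5-(furan-3-yl)-2-methylpent-2-en-1-ol | OC/C(C)=C/CCc1ccoc1 | intermediate
9 | 3-[(3E)-5-bromo-4-methylpent-3-en-1-yl]furan | BrC/C(C)=C/CCc1ccoc1 | intermediate
10 | chloro[(2E)-5-(1,3-dioxolan-2-yl)-3-methylpent-2-en-1-yl]barium | C1(CC/C(C)=C/C[Ba]Cl)OCCO1 | intermediate
11 | 2-[(3E,7E)-10-(furan-3-yl)-3,7-dimethyldeca-3,7-dien-1-yl]-1,3-dioxolane | C1(CC/C(C)=C/CC/C(C)=C/CCc2ccoc2)OCCO1 | intermediate
12 | 2,5-endoperoxide of 11 (2,3,7-trioxabicyclo[2.2.1]hept-5-ene carrying the chain at C5, next to the bridgehead) | C1(CC/C(C)=C/CC/C(C)=C/CCC2=CC3OOC2O3)OCCO1 | intermediate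
13 | 4-[(3E,7E)-10-(1,3-dioxolan-2-yl)-4,8-dimethyldeca-3,7-dien-1-yl]-5-hydroxyfuran-2(5H)-one (C5 epimers) | C1(CC/C(C)=C/CC/C(C)=C/CCC2=CC(=O)OC2O)OCCO1 | intermediate
14 | sodium (2Z,6E,10E)-13-(1,3-dioxolan-2-yl)-3-(hydroxymethyl)-7,11-dimethyltrideca-2,6,10-trienoate | C1(CC/C(C)=C/CC/C(C)=C/CC/C(CO)=C/C(=O)[O-])OCCO1.[Na+] | intermediate
15 | 4-[(3E,7E)-10-(1,3-dioxolan-2-yl)-4,8-dimethyldeca-3,7-dien-1-yl]furan-2(5H)-one | C1(CC/C(C)=C/CC/C(C)=C/CCC2=CC(=O)OC2)OCCO1 | intermediate
16 | (4E,8E)-4,8-dimethyl-11-(5-oxo-2,5-dihydrofuran-3-yl)undeca-4,8-dienal | O=CCC/C(C)=C/CC/C(C)=C/CCC1=CC(=O)OC1 | intermediate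
17 | (S)-5-(hydroxymethyl)dihydrofuran-2(3H)-one | OC[C@@H]1CCC(=O)O1 | starting material
18 | (S)-5-oxotetrahydrofuran-2-carbaldehyde | O=C[C@@H]1CCC(=O)O1 | intermediate
19 | (S)-5-(2-methylprop-1-en-1-yl)dihydrofuran-2(3H)-one | CC(C)=C[C@@H]1CCC(=O)O1 | intermediate
20 | diethyl (5S)-5-(2-methylprop-1-en-1-yl)-4,5-dihydrofuran-2-yl phosphate | CC(C)=C[C@@H]1CC=C(OP(=O)(OCC)OCC)O1 | intermediate
21 | diethyl [(5S)-5-(2-methylprop-1-en-1-yl)-2-oxotetrahydrofuran-3-yl]phosphonate (C3 epimers) | CC(C)=C[C@@H]1CC(P(=O)(OCC)OCC)C(=O)O1 | intermediate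
22 | (3E,5S)-3-[(4E,8E)-4,8-dimethyl-11-(5-oxo-2,5-dihydrofuran-3-yl)undeca-4,8-dien-1-ylidene]-5-(2-methylprop-1-en-1-yl)dihydrofuran-2(3H)-one | CC(C)=C[C@@H]1C/C(=C\CC/C(C)=C/CC/C(C)=C/CCC2=CC(=O)OC2)C(=O)O1 | target

**Totals.** Total step count: 12. Longest linear sequence: 7 steps (3, 4, 5, 6, 7, 8, 12).

**Steps most likely to fail**

Step 6. Regiocontrol may erode through γ-attack at either allyl terminus, and allyl–halogen exchange may lead to homo-coupling. The fallback sets out from 3 and comes back at 11. Displacement of the chloride of 3 with sodium benzenesulfinate (DMF, rt) should give 2-[(3E)-3-methyl-5-(phenylsulfonyl)pent-3-en-1-yl]-1,3-dioxolane F1. Its α-sulfonyl carbanion (n-BuLi, THF, −78 °C) is alkylated by bromide 9 in a geometry-retentive Julia–Biellmann coupling to 3-[(3E,7E)-10-(1,3-dioxolan-2-yl)-4,8-dimethyl-6-(phenylsulfonyl)deca-3,7-dien-1-yl]furan F2. Palladium-catalysed hydride displacement (PdCl2(dppp), LiBHEt3, THF, 0 °C) at the less substituted allyl terminus then removes the sulfonyl group and gives 11.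

Step 12. The olefination may be incompletely E-selective, and the amine base may move the new exocyclic double bond into the ring. The fallback sets out from 19 and comes back at 22. α-Bromination through the silyl ketene acetal (LiHMDS, TMSCl, THF, −78 °C; then NBS) should give (5S)-3-bromo-5-(2-methylprop-1-en-1-yl)dihydrofuran-2(3H)-one F3. Triphenylphosphine (THF, reflux) gives [(5S)-5-(2-methylprop-1-en-1-yl)-2-oxotetrahydrofuran-3-yl]triphenylphosphonium bromide F4, and aqueous NaOH gives the stabilised ylide (5S)-5-(2-methylprop-1-en-1-yl)-3-(triphenyl-λ5-phosphanylidene)dihydrofuran-2(3H)-one F5. Under neutral conditions (toluene, 80 °C) F5 condenses with aldehyde 16 in a Wittig reaction that is E-selective for α-alkylidene lactones, giving 22.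

Step 4. Over-oxidation to the enal, competing oxidation at the allylic CH2 and oxidative degradation of the furan may leave little alcohol. The fallback sets out from 5 and comes back at 8. Heck reaction of 3-bromofuran 5 with allyl alcohol (Pd(OAc)2, Bu4NCl, NaHCO3, DMF, 50 °C; arylation followed by chain-walking to the carbonyl) should give 3-(furan-3-yl)propanal F6. Wittig reaction with ethyl 2-(triphenylphosphoranylidene)propanoate (CH2Cl2, rt) gives ethyl (2E)-5-(furan-3-yl)-2-methylpent-2-enoate F7, and DIBAL-H (CH2Cl2, −78 °C) gives 8.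

**Further compounds**
F1 | step 6 | 2-[(3E)-3-methyl-5-(phenylsulfonyl)pent-3-en-1-yl]-1,3-dioxolane | C1(CC/C(C)=C/CS(=O)(=O)c2ccccc2)OCCO1
F2 | step 6 | 3-[(3E,7E)-10-(1,3-dioxolan-2-yl)-4,8-dimethyl-6-(phenylsulfonyl)deca-3,7-dien-1-yl]furan (racemic at C6) | C1(CC/C(C)=C/C(C/C(C)=C/CCc2ccoc2)S(=O)(=O)c2ccccc2)OCCO1
F3 | step 12 | (5S)-3-bromo-5-(2-methylprop-1-en-1-yl)dihydrofuran-2(3H)-one (C3 epimers) | CC(C)=C[C@@H]1CC(Br)C(=O)O1
F4 | step 12 | [(5S)-5-(2-methylprop-1-en-1-yl)-2-oxotetrahydrofuran-3-yl]triphenylphosphonium bromide | CC(C)=C[C@@H]1CC([P+](c2ccccc2)(c2ccccc2)c2ccccc2)C(=O)O1.[Br-]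
F5 | step 12 | (5S)-5-(2-methylprop-1-en-1-yl)-3-(triphenyl-λ5-phosphanylidene)dihydrofuran-2(3H)-one | CC(C)=C[C@@H]1CC(=P(c2ccccc2)(c2ccccc2)c2ccccc2)C(=O)O1
F6 | step 4 | 3-(furan-3-yl)propanal | O=CCCc1ccoc1
F7 | step 4 | ethyl (2E)-5-(furan-3-yl)-2-methylpent-2-enoate | CCOC(=O)/C(C)=C/CCc1ccoc1
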